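**Retrosynthetic overview**
1. Target ⇒ cut the N1–acyl bond to give 3-acetyl-5-isobutyltetramic acid and (E)-dodec-2-enoyl chloride; cut the C3–acetyl bond to give the N-Boc-5-isobutylpyrrolidine-2,4-dione and acetic acid.
2. Structural feature used: in the only ring (pyrrolidine-2,4-dione, N1–C2–C3–C4–C5), C2 is a carbonyl carbon bonded to nothing but N1 and C3, so it can be brought in as carbon monoxide.
3. Key disconnection: N1–C2 and C2–C3 together ⇒ Boc-D-leucine diazoketone (carbene at C3) and CO; carbonylation gives an acylketene that the carbamate N–H closes.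
4. Diazoketone ⇒ Boc-D-leucine (as a mixed anhydride) and trimethylsilyldiazomethane; the (R) centre at C5 is bought with D-leucine and only carried along.
5. Ring order: one ring, formed in the key step; the acetyl and dodecenoyl groups follow.

Key step: step 2

Assumption: all tetramic acids of the route equilibrate between keto and enol tautomers; each is drawn in one tautomeric form, the target in the enol form of the given SMILES.

**Step 1**
Reactants: 1 Boc-D-leucine; 2 isobutyl chloroformate; 3 trimethylsilyldiazomethane
Product: 5 tert-butyl (R)-(1-diazo-5-methyl-2-oxohexan-3-yl)carbamate, via mixed isobutyl carbonic anhydride 4 (not isolated)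
Conditions: i-BuOCOCl, N-methylmorpholine, THF, −15 °C; then TMSCHN2 (2 M in hexanes), MeCN, 0 °C → rt; aqueous work-up
Reagents that add atoms: none
Why: mixed-anhydride activation followed by C-acylation of the diazoalkane (first half of an Arndt–Eistert homologation, with trimethylsilyldiazomethane in place of diazomethane) should give the α-diazoketone, the silyl group being lost to the carbonate leaving group or on aqueous work-up, while the urethane N-protection and the low temperature keep the D-leucine centre from racemising through an oxazolone.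

**Step 2**
Reactants: 5 tert-butyl (R)-(1-diazo-5-methyl-2-oxohexan-3-yl)carbamate; 6 carbon monoxide
Product: 8 tert-butyl (R)-2-isobutyl-3,5-dioxopyrrolidine-1-carboxylate, via acylketene 7 (not isolated)
Conditions: Pd2(dba)3 (2.5 mol %), CO (1 atm), dry toluene, 50 °C, slow addition of 5 at high dilution
Reagents that add atoms: none
Why: Proposed new method: zerovalent palladium from Pd2(dba)3 should decompose diazoketone 5 with loss of N2 to a palladium carbene at C3, and migratory insertion of CO should then form the C2–C3 bond and release acylketene 7. The carbamate N–H adds to the sp ketene carbon C2 (N1–C2 bond) in a 5-exo-dig closure, the attacked C=O π bond lying outside the new ring, and tautomerisation gives the pyrrolidine-2,4-dione 8. The closest known reactions are the palladium-catalysed carbonylation of α-diazo ketones under a CO balloon with capture of the acylketene by external amines, and the thermal cyclisation of the same kind of acylketene (from acyl Meldrum's acids) onto a Boc-carbamate nitrogen; joining the two in one substrate is the untested part. No stereocentre is formed: C5 from D-leucine is a spectator, and the base-free, neutral medium should protect this α-amino ketone centre from enolisation. The selectivity needed is CO insertion at the carbene ahead of Wolff 1,2-shift, N–H insertion to the azetidin-3-one and carbene dimerisation; a CO-saturated solution, a temperature far below that of thermal Wolff rearrangement and a low stationary concentration of 5 should secure it. The carbamate N–H, placed to close a five-membered ring, should outrun intermolecular dimerisation of the ketene.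

**Step 3**
Reactants: 8 tert-butyl (R)-2-isobutyl-3,5-dioxopyrrolidine-1-carboxylate
Product: 10 tert-butyl (R)-4-acetyl-3-hydroxy-2-isobutyl-5-oxo-2,5-dihydro-1H-pyrrole-1-carboxylate, via enol acetate 9 (not isolated)
Conditions: AcOH, DCC, DMAP (1.3 equiv), CH2Cl2, 0 °C → rt; cold dilute acid wash
Reagents that add atoms: acetic acid, CC(=O)O
Why: Steglich-type O-acylation of the C4 enol gives the enol acetate, which DMAP converts by O-to-C acyl migration (anionic Fries-type shift, the standard 3-acylation of tetramic acids) into the 3-acetyl compound, the equilibrium being pulled over by formation of the stabilised tricarbonyl anion.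

**Step 4**
Reactants: 10 tert-butyl (R)-4-acetyl-3-hydroxy-2-isobutyl-5-oxo-2,5-dihydro-1H-pyrrole-1-carboxylate
Product: 11 (R)-3-acetyl-4-hydroxy-5-isobutyl-1,5-dihydro-2H-pyrrol-2-one
Conditions: TFA, CH2Cl2, 0 °C → rt
Reagents that add atoms: none
Why: acidolytic carbamate cleavage (Boc removal through the tert-butyl cation, giving isobutene and CO2) leaves the acid-stable 3-acyltetramic acid untouched and, being non-basic, does not disturb C5.

**Step 5**
Reactants: 12 (E)-dodec-2-enoic acid
Product: 13 (E)-dodec-2-enoyl chloride
Conditions: (COCl)2, DMF (cat.), CH2Cl2, 0 °C → rt; evaporate, use crude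
Reagents that add atoms: oxalyl chloride, O=C(Cl)C(Cl)=O
Why: acid chloride formation with oxalyl chloride under catalytic Vilsmeier activation is neutral and cold enough to keep the conjugated E double bond in place.

**Step 6**
Reactants: 11 (R)-3-acetyl-4-hydroxy-5-isobutyl-1,5-dihydro-2H-pyrrol-2-one; 13 (E)-dodec-2-enoyl chloride
Product: 15 Reutericyclin C, via dilithium dianion 14 (not isolated)
Conditions: n-BuLi (2.1 equiv), THF, −78 °C; then 13, −78 → 0 °C; 1 M HCl work-up
Reagents that add atoms: none
Why: N-acylation of a 3-acyltetramic acid through its O,N-dianion: the first equivalent of n-BuLi forms the tricarbonyl enolate, the second removes the lactam N–H, and the localised, more nucleophilic nitrogen anion should attack the acid chloride in preference to the delocalised enolate oxygens, while the enolate charge keeps C5–H from being removed at −78 °C.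

**Compound list**
1 | Boc-D-leucine, (R)-2-[(tert-butoxycarbonyl)amino]-4-methylpentanoic acid | CC(C)C[C@@H](NC(=O)OC(C)(C)C)C(=O)O | starting material
2 | isobutyl chloroformate | CC(C)COC(Cl)=O | starting material
3 | trimethylsilyldiazomethane | C[Si](C)(C)C=[N+]=[N-] | starting material
4 | mixed isobutyl carbonic anhydride of Boc-D-leucine (not isolated) | CC(C)C[C@@H](NC(=O)OC(C)(C)C)C(=O)OC(=O)OCC(C)C | intermediate
5 | tert-butyl (R)-(1-diazo-5-methyl-2-oxohexan-3-yl)carbamate | CC(C)C[C@@H](NC(=O)OC(C)(C)C)C(=O)C=[N+]=[N-] | intermediate
6 | carbon monoxide | [C-]#[O+] | starting material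
7 | acylketene, tert-butyl (R)-(6-methyl-1,3-dioxohept-1-en-4-yl)carbamate (not isolated) | CC(C)C[C@@H](NC(=O)OC(C)(C)C)C(=O)C=C=O | intermediate
8 | tert-butyl (R)-2-isobutyl-3,5-dioxopyrrolidine-1-carboxylate | CC(C)C[C@@H]1C(=O)CC(=O)N1C(=O)OC(C)(C)C | intermediate
9 | enol acetate, tert-butyl (R)-3-acetoxy-2-isobutyl-5-oxo-2,5-dihydro-1H-pyrrole-1-carboxylate (not isolated) | CC(C)C[C@@H]1C(OC(C)=O)=CC(=O)N1C(=O)OC(C)(C)C | intermediate
10 | tert-butyl (R)-4-acetyl-3-hydroxy-2-isobutyl-5-oxo-2,5-dihydro-1H-pyrrole-1-carboxylate | CC(C)C[C@@H]1C(O)=C(C(C)=O)C(=O)N1C(=O)OC(C)(C)C | intermediate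
11 | (R)-3-acetyl-4-hydroxy-5-isobutyl-1,5-dihydro-2H-pyrrol-2-one | CC(C)C[C@@H]1C(O)=C(C(C)=O)C(=O)N1 | intermediate
12 | (E)-dodec-2-enoic acid | CCCCCCCCC/C=C/C(=O)O | starting material
13 | (E)-dodec-2-enoyl chloride | CCCCCCCCC/C=C/C(=O)Cl | intermediate
14 | dilithium O,N-dianion of 11 (not isolated) | CC(C)C[C@@H]1C([O-])=C(C(C)=O)C(=O)[N-]1.[Li+].[Li+] | intermediate
15 | Reutericyclin C, (R)-3-acetyl-1-[(E)-dodec-2-enoyl]-4-hydroxy-5-isobutyl-1,5-dihydro-2H-pyrrol-2-one | CCCCCCCCC/C=C/C(=O)N1C(=O)C(C(C)=O)=C(O)[C@H]1CC(C)C | target

**Step count**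
Total steps: 6. Longest linear sequence: 5 steps (steps 1, 2, 3, 4 and 6, from Boc-D-leucine); step 5 prepares the side-chain acid chloride.

**Steps most likely to fail**

Step 2 (proposed new method). The palladium carbene may be diverted before CO insertion: insertion into the carbamate N–H to a four-membered ring, carbene dimerisation, or insertion into the acidic C3–H or O–H of product already formed. The acylketene may also be consumed by traces of water or by dimerisation. The fallback uses known chemistry and sets out from 1. Condensation with Meldrum's acid (DCC, DMAP, CH2Cl2, 0 °C) should give tert-butyl (R)-[1-(2,2-dimethyl-4,6-dioxo-1,3-dioxan-5-ylidene)-1-hydroxy-4-methylpentan-2-yl]carbamate F1. Heating this in ethyl acetate at reflux should expel acetone and CO2, pass through the same acylketene 7 and close the ring thermally. The route is rejoined at 8.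

Step 6. Acylation may go to an enolate oxygen or occur twice, the second deprotonation may be incomplete, or the C5 configuration may erode under the strongly basic conditions. The fallback moves N-acylation ahead of C-acetylation, onto a substrate with a single acidic site, and sets out from 8. Mitsunobu O-methylation (MeOH, PPh3, DIAD, THF) should give tert-butyl (R)-2-isobutyl-3-methoxy-5-oxo-2,5-dihydro-1H-pyrrole-1-carboxylate F2. Boc removal (TFA, CH2Cl2) should give (R)-5-isobutyl-4-methoxy-1,5-dihydro-2H-pyrrol-2-one F3. Deprotonation of its only N–H (n-BuLi, 1 equiv, THF, −78 °C) and acylation with 13 should give (R)-1-[(E)-dodec-2-enoyl]-5-isobutyl-4-methoxy-1,5-dihydro-2H-pyrrol-2-one F4. Acid hydrolysis of the enol ether (aqueous HCl, THF) should give (R)-1-[(E)-dodec-2-enoyl]-5-isobutylpyrrolidine-2,4-dione F5. 3-Acetylation as in step 3 (AcOH, DCC, DMAP) then comes back to the route at 15; steps 3, 4 and 6 are replaced.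

Step 3. The O-to-C acyl migration may stall at the enol acetate, or the nucleophilic catalyst may attack the Boc-imide and open or deprotect the ring. The fallback acylates the N-unprotected dione under Lewis acid and sets out from 8. TFA in CH2Cl2 should give (R)-5-isobutylpyrrolidine-2,4-dione F6. Acetyl chloride in BF3·OEt2 at about 70–80 °C should acylate C3 directly and give the difluoroboron chelate of (R)-3-acetyl-5-isobutylpyrrolidine-2,4-dione F7. Methanolysis (MeOH, reflux) should release 11, where the route is rejoined before step 6.

**Further compounds**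
F1 | step 2 | tert-butyl (R)-[1-(2,2-dimethyl-4,6-dioxo-1,3-dioxan-5-ylidene)-1-hydroxy-4-methylpentan-2-yl]carbamate | CC(C)C[C@@H](NC(=O)OC(C)(C)C)C(O)=C1C(=O)OC(C)(C)OC1=O
F2 | step 6 | tert-butyl (R)-2-isobutyl-3-methoxy-5-oxo-2,5-dihydro-1H-pyrrole-1-carboxylate | CC(C)C[C@@H]1C(OC)=CC(=O)N1C(=O)OC(C)(C)C
F3 | step 6 | (R)-5-isobutyl-4-methoxy-1,5-dihydro-2H-pyrrol-2-one | CC(C)C[C@@H]1C(OC)=CC(=O)N1
F4 | step 6 | (R)-1-[(E)-dodec-2-enoyl]-5-isobutyl-4-methoxy-1,5-dihydro-2H-pyrrol-2-one | CCCCCCCCC/C=C/C(=O)N1C(=O)C=C(OC)[C@H]1CC(C)C
F5 | step 6 | (R)-1-[(E)-dodec-2-enoyl]-5-isobutylpyrrolidine-2,4-dione | CCCCCCCCC/C=C/C(=O)N1C(=O)CC(=O)[C@H]1CC(C)C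
F6 | step 3 | (R)-5-isobutylpyrrolidine-2,4-dione | CC(C)C[C@@H]1C(=O)CC(=O)N1
F7 | step 3 | difluoroboron chelate of (R)-3-acetyl-5-isobutylpyrrolidine-2,4-dione (boron bridging the C4 oxygen and the acetyl oxygen) | CC(C)C[C@H]1NC(=O)C2=C1O[B-](F)(F)[O+]=C2C
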